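The numbers in the tables come from a simulation for an exercise; noise was put on by code.

- spring: starting material 6.5 mM; run made earlier
- flask: starting material 13 mM; time 6.0 min

spring run (percent of the starting material charged)

| time / s | isomer of the product A / % | target / % |
|---|---|---|
| 10.0 | 3.4 | 16.6 |
| 12.0 | 3.6 | 16.5 |
| 20.0 | 5.6 | 15.2 |
| 30.0 | 7.1 | 14.0 |
| 50.0 | 11.1 | 11.3 |
| 80.0 | 14.2 | 8.9 |

(standard deviation of a reading: 0.3 percentage points)

- percentages count the starting material that a species holds: one homo dimer counts as two
- the numbers in the tables scatter with a standard deviation of 0.3 percentage points
- steps thought possible: starting material <-> target; starting material <-> isomer of the product A; target -> over-reaction product; 2 starting material -> homo dimer; target <-> isomer of the product B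

- ratio of isomer of the product A to target at 0.80 s
- ratio of isomer of the product A to target at 6.0 min
- which of isomer of the product A and target there is more of at 6.0 min

A small charge of starting material, 6.5 mM, made the spring run. The flask takes 13 mM, twice that.

Examiner: What do the spring readings show of target?

Candidate: Target holds 16.6 % of the charge at 10.0 s and 8.9 % at 80.0 s. So I read a target lifetime, the time in which target falls by a factor of e after its burst, as 112 s. This treats the fall in the spring run as pseudo-first-order, at that charge.

Examiner: What does it give at 6.0 min?

Candidate: Carried forward from the first spring reading, it gives an estimate for the flask of 0.735 % of the charge as target. In the spring run, isomer of the product A reads 14.2 % at 80.0 s and is still rising. Held there, it gives a ratio of 19.3, which I take as the low side.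

Examiner: The weak spot?

Candidate: The spring run has one charge, so it cannot show how the lifetime moves with charge. I keep the lifetime unchanged, and that is my risk.

Examiner: And at 0.80 s?

Candidate: That lies before the first reading. The spring ratio rises from 0.205 at 10.0 s, so I expect less than that, but I can't place it.

The forecast says 0.025 at the early time, within 0.01 to 0.08. At the late time it says 25, within 7 to 60, with isomer of the product A ahead. Its ground for target is “then it decays roughly first-order”. My late ratio is lower than its figure.

The flask gives 0.0701 at 0.80 s and 21.1 at 6.0 min, with isomer of the product A ahead, 21.1 % against 0.999 %.

    starting material ⇌ target (K = 0.341, k = 0.0738 /s)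
    starting material ⇌ isomer of the product A (K = 97.0, k = 0.00456 /s)
    target → over-reaction product (k = 0.00801 /s)
    2 starting material → homo dimer (k = 1.92 /M/s)
    target ⇌ isomer of the product B (K = 0.870, k = 0.0958 /s)

At 6.00 min the flask makes target at 0.480 of the rate at which it uses it up, each step taken net. The lifetime of 112 s gave 0.735 %, less than the flask's 0.999 %. The lifetime takes no account of charge, so the same reckoning gives the same estimate for the neighbour flask at 32 mM, and that neighbour flask ends with 0.485 % of target, less than the estimate.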